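Turnovers, millimoles of target per millimole of free catalyst charged, are the unit we reckon in. The flask in question is the east run carried to 10 min.

| flask | starting material | second substrate | free catalyst | remark | time |
|---|---|---|---|---|---|
| east | 14 mM | 14 mM | 28 µM | the very flask that is asked about, followed so far |  |
| south-east | 14 mM | 14 mM | 19 µM | run made earlier |  |
| flask | 14 mM | 14.0 mM | 28 µM |  | 10 min |

- east (time / min: target / %): 0.833: 17.1; 1.33: 22.4; 2.00: 30.7; 4.00: 41.8; 6.00: 43.3; 10.0: 47.7
- south-east (time / min: target / %): 0.667: 9.4; 1.33: 15.8; 2.00: 21.1; 2.50: 23.6; 3.00: 25.2; 4.00: 28.5

(scatter of a reading: 1 percentage point)

- what is taken out of target is counted as made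
- reactions considered so far: starting material + free catalyst <-> catalyst intermediate A; catalyst intermediate A -> free catalyst + target; second substrate + free catalyst <-> catalyst intermediate B; catalyst intermediate B -> free catalyst + second product; starting material + catalyst intermediate B -> spent catalyst A; catalyst intermediate B -> spent catalyst B
- additions bring no volume worth counting

- red: at 10 min add free catalyst, 100% of the amount charged, then wait 10 min
- violet: at 10 min take out 90% of the target then present, then wait 10 min
- blue: at 10 min add starting material, 50.0% of the amount charged, then wait 10 min
- teal: change nothing and wait 10 min more

- target, in percent of the starting material first charged, at 10 min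
- what to do for the largest gain in target; "none" if nothing gains more than 2 percentage points (red / violet / blue / teal / none)
- target present, with what was taken out counted in, in percent of the starting material first charged, after violet
- target present, with what was taken out counted in, in percent of the starting material first charged, after teal

At 4.00 min east reads 41.8% and south-east 28.5%, a ratio of 1.47 against 1.47 in catalyst charged. If live catalyst decays exponentially and the rate per live catalyst holds constant, the rate integrates in closed form to a ceiling, initial rate over decay constant, and with that decay constant fixed the ceiling scales with the charge. East flattens with 52.3% of the starting material not read as target at its last reading, so we read the stop as catalyst death, not a shortage of starting material. We therefore carry the turnover number (TON), the target made per catalyst charged over the catalyst's working life, here as read from east's last reading: 239. By our reckoning, red's fresh charge at that TON makes 48 percentage points more target.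

The forecast gives 47% (45.5% to 48.5%) now, 48% (46% to 52%) after violet, 48% (46% to 51%) after teal, and red as best, with perhaps 25 points or more from it, where we reckon 48 points. Its ground: “the stall comes from catalyst death”.

The simulation gives 47.2% now, 47.7% after violet and 47.7% after teal. Best is red, which gains 43 points, while blue gains 0.89 points.

    starting material + free catalyst ⇌ catalyst intermediate A (K = 131 L mol⁻¹, k = 1560 L mol⁻¹ s⁻¹)
    catalyst intermediate A → free catalyst + target (k = 5.16 s⁻¹)
    second substrate + free catalyst ⇌ catalyst intermediate B (K = 180 L mol⁻¹, k = 569 L mol⁻¹ s⁻¹)
    catalyst intermediate B → free catalyst + second product (k = 8.38 s⁻¹)
    starting material + catalyst intermediate B → spent catalyst A (k = 0.535 L mol⁻¹ s⁻¹)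
    catalyst intermediate B → spent catalyst B (k = 0.0331 s⁻¹)

Red's gain, taken per catalyst added, comes to 213 turnovers, fewer than the 239 we carried. The same TON on the south-east charge gives 32.4%, and the south-east run, carried on, stands at 32.1% at 10 min. In the asked flask, catalyst intermediate A passed on to free catalyst and target with free catalyst at 22.5% of the catalyst charged at 1.00 min, and that step had done half of its turnover up to 10 min by 1.29 min. By 10.0 min free catalyst stood at 0.521%, with 84.4% as spent catalyst B and 14.5% as spent catalyst A, while starting material stood at 52.7%.

The runs are simulated from invented constants; the scatter is artificial.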